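**Plan**
The target is achiral. Ring A (C1 OH, C2 O-aryl, C3 Br, C4 H, C5 H, C6 Br) is joined through the C2 oxygen to ring B, a 2,4-dibromophenyl group.
Enabling feature: C6 of ring A is a C–Br carbon between the oxygen-bearing C1 and the unsubstituted C5. A CBr2 unit ends up in that position once it has added to a C1=C5 silyl enol ether and the cyclopropane has opened.
Retrosynthetic cuts, in order: O–Si; C1–C6 and C5–C6 (C6 leaves as dibromocarbene and ring A contracts to a 2-silyloxycyclopentadiene); the dienol ether O–Si; C3–Br; C2–O(aryl); the epoxide oxygen.
Forward: ring B and the five-membered carbocycle are bought. The carbocycle takes on the aryloxy group at C2, bromine at C3 and the silyloxy group at C1, is enlarged to aromatic ring A in one operation, and is then desilylated.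
Stereochemistry: none has to be set. The stereocentres of the racemic intermediates (epoxide, hydroxy ether, dibromide, dibromocyclopropane) are all erased by elimination or aromatisation.

Key step: step 5

Remark: the ring A numbers are also used for the five-membered precursors (C6 is the carbon still missing). The SMILES of racemic intermediates with two stereocentres show one enantiomer.

Step 1
Reactants: 1 cyclopent-2-en-1-one
Product: 2 rac-cis-2,3-epoxycyclopentan-1-one
Conditions: 30% aq H2O2 (1.5 equiv), NaOH (cat.), MeOH, 0 °C
Reagents that add atoms: hydrogen peroxide, OO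
Why: Weitz–Scheffer epoxidation: hydroperoxide anion adds to C3 of the enone and the enolate closes onto oxygen with loss of hydroxide, which in a five-membered ring can only give the cis-fused epoxide, formed as a racemate whose two stereocentres are erased again in step 2.

Step 2
Reactants: 2 rac-cis-2,3-epoxycyclopentan-1-one, 3 2,4-dibromophenol
Product: 5 2-(2,4-dibromophenoxy)cyclopent-2-en-1-one, via trans-hydroxy ketone 4 (not isolated)
Conditions: Cs2CO3 (0.3 equiv), DMF, 2 added slowly to 3, 50 → 80 °C
Reagents that add atoms: none
Why: Epoxy ketone to 2-aryloxyenone conversion: the phenoxide opens the epoxide by SN2 attack at C2, the carbon activated by the neighbouring carbonyl group, with inversion (hence trans-4), and E1cB loss of the C3 hydroxyl then removes both stereocentres and returns hydroxide, so that base is needed only in catalytic amount and the sensitive epoxy ketone never meets anything stronger than a phenoxide.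

Step 3
Reactants: 5 2-(2,4-dibromophenoxy)cyclopent-2-en-1-one
Product: 7 3-bromo-2-(2,4-dibromophenoxy)cyclopent-2-en-1-one, via trans-dibromide 6 (not isolated)
Conditions: Br2 (1.05 equiv), CH2Cl2, −20 → 0 °C, dark; then Et3N (1.5 equiv), 0 °C
Reagents that add atoms: bromine, BrBr
Why: Bromine addition and dehydrobromination, the standard enone halogenation, here steered to C3: anti addition gives the trans dibromide, C2 carries no hydrogen and its bromide is an α-bromo ether that ionises with the help of the aryloxy oxygen, so Et3N restores the conjugated enone by taking the proton from C3 and bromine stays there, as in the C3 bromination of cyclopentane-1,2-dione enols and their ethers, while ring B with its two bromines is too deactivated to react with Br2 at 0 °C without a Lewis acid.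

Step 4
Reactants: 7 3-bromo-2-(2,4-dibromophenoxy)cyclopent-2-en-1-one
Product: 9 tert-butyl{[4-bromo-5-(2,4-dibromophenoxy)cyclopenta-1,4-dien-1-yl]oxy}dimethylsilane, via lithium dienolate 8 (not isolated)
Conditions: LiN(SiMe3)2 (1.05 equiv), THF, −78 °C, 7 added to the base; TBSOTf (1.1 equiv), −78 °C; solvent exchanged for cold pentane, LiOTf filtered off, solution kept at −78 °C and used at once
Reagents that add atoms: tert-butyldimethylsilyl trifluoromethanesulfonate (TBSOTf), CC(C)(C)[Si](C)(C)OS(=O)(=O)C(F)(F)F
Why: Kinetic enolisation of a conjugated enone at the α′ carbon followed by O-silylation: the hindered amide takes the C5 proton next to the carbonyl faster than the C4 proton, inverse addition prevents enolate equilibration through free ketone, LiN(SiMe3)2 is too weak a base to metalate the ring B hydrogen flanked by two bromines (a risk with LiN(iPr)2), and the silyl triflate traps the cross-conjugated dienolate on oxygen already at −78 °C, below the range in which 1,5-hydrogen shifts or Diels–Alder dimerisation of the cyclopentadiene set in.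

Step 5
Reactants: 9 tert-butyl{[4-bromo-5-(2,4-dibromophenoxy)cyclopenta-1,4-dien-1-yl]oxy}dimethylsilane, 10 bromoform
Product: 13 tert-butyl[3,6-dibromo-2-(2,4-dibromophenoxy)phenoxy]dimethylsilane, via tribromomethyllithium 11 (not isolated), via dibromocyclopropane 12 (not isolated)
Conditions: 10 (3.3 equiv), LiN(SiMe3)2 (3.0 equiv), THF–Et2O–pentane 4:1:1, −110 °C; precooled pentane solution of 9, −110 → −60 °C; Et3N (3 equiv), → 20 °C
Reagents that add atoms: bromoform 10, BrC(Br)Br
Why: Tribromomethyllithium 11 is made first, so that no amide base is left when 9 arrives, and on warming it transfers CBr2 to the C1=C5 double bond in a concerted (2+1) cheletropic addition that forms C1–C6 and C5–C6; in 12 the endo bromide then ionises while the C1–C5 bond breaks in a disrotatory two-electron electrocyclic opening. The cation released is the arenium ion of 13 protonated at C4, para to the silyloxy group that stabilises it, and Et3N removes that proton to complete aromatic ring A with loss of HBr overall. The closest known reactions are the dihalocarbene enlargement of cyclopentadienes and indenes to halobenzenes and halonaphthalenes (the carbocyclic counterpart of the Ciamician–Dennstedt rearrangement), the homologation of cyclic silyl enol ethers to α-haloenones and the conversion of 3-silyloxyindenes into 2-halo-1-naphthols. Ring A therefore closes by one-carbon ring enlargement, that is closure of the three-membered ring on the five-membered one followed by cleavage of the shared bond of the bicyclo[3.1.0]hexene, and not by an end-to-end cyclisation. The two stereocentres of 12 (C1 and C5, cis-fused by necessity, racemic) disappear on aromatisation, so no stereocontrol is required. What the step needs is site selectivity and an unscrambled diene: the electrophilic carbenoid prefers C1=C5, a trisubstituted silyl enol ether with an unhindered C5–H terminus, to C2=C3, which is tetrasubstituted, bromine-deactivated and fed only by the weak donor dibromophenoxy, while the temperature below −60 °C stops 1,5-hydrogen shifts and the acidic C4H2 group meets only the feebly basic CBr3 anion and HN(SiMe3)2 instead of an alkoxide.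

Step 6
Reactants: 13 tert-butyl[3,6-dibromo-2-(2,4-dibromophenoxy)phenoxy]dimethylsilane
Product: 14 3,6-dibromo-2-(2,4-dibromophenoxy)phenol
Conditions: Bu4NF (1.1 equiv), AcOH (1.1 equiv), THF, 0 °C
Reagents that add atoms: none
Why: Fluoride-induced cleavage of an aryl silyl ether, driven by the Si–F bond and by the good leaving ability of a phenoxide flanked by bromine and aryloxy groups; the acetic acid buffer protonates the phenoxide at once, and the aryl bromides and the diaryl ether are inert to these conditions.

**Compound list**
1 | cyclopent-2-en-1-one | O=C1C=CCC1 | starting material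
2 | rac-cis-2,3-epoxycyclopentan-1-one (6-oxabicyclo[3.1.0]hexan-2-one) | O=C1CC[C@@H]2O[C@H]12 | intermediate
3 | 2,4-dibromophenol | Oc1ccc(Br)cc1Br | starting material
4 | rac-trans-2-(2,4-dibromophenoxy)-3-hydroxycyclopentan-1-one | O=C1CC[C@H](O)[C@H]1Oc1ccc(Br)cc1Br | intermediate
5 | 2-(2,4-dibromophenoxy)cyclopent-2-en-1-one | O=C1CCC=C1Oc1ccc(Br)cc1Br | intermediate
6 | rac-trans-2,3-dibromo-2-(2,4-dibromophenoxy)cyclopentan-1-one | O=C1CC[C@H](Br)[C@]1(Br)Oc1ccc(Br)cc1Br | intermediate
7 | 3-bromo-2-(2,4-dibromophenoxy)cyclopent-2-en-1-one | O=C1CCC(Br)=C1Oc1ccc(Br)cc1Br | intermediate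
8 | lithium 4-bromo-5-(2,4-dibromophenoxy)cyclopenta-1,4-dien-1-olate (cross-conjugated dienolate, C1=C5 and C2=C3) | [Li]OC1=CCC(Br)=C1Oc1ccc(Br)cc1Br | intermediate
9 | tert-butyl{[4-bromo-5-(2,4-dibromophenoxy)cyclopenta-1,4-dien-1-yl]oxy}dimethylsilane (route numbering: C5H=C1(OTBS)–C2(OAr)=C3(Br), C4H2) | CC(C)(C)[Si](C)(C)OC1=CCC(Br)=C1Oc1ccc(Br)cc1Br | intermediate
10 | bromoform | BrC(Br)Br | starting material
11 | tribromomethyllithium | [Li]C(Br)(Br)Br | intermediate
12 | rac-tert-butyl{[3,6,6-tribromo-2-(2,4-dibromophenoxy)bicyclo[3.1.0]hex-2-en-1-yl]oxy}dimethylsilane | CC(C)(C)[Si](C)(C)O[C@@]12C(Oc3ccc(Br)cc3Br)=C(Br)C[C@@H]1C2(Br)Br | intermediate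
13 | tert-butyl[3,6-dibromo-2-(2,4-dibromophenoxy)phenoxy]dimethylsilane | CC(C)(C)[Si](C)(C)Oc1c(Br)ccc(Br)c1Oc1ccc(Br)cc1Br | intermediate
14 | 3,6-dibromo-2-(2,4-dibromophenoxy)phenol (CNP0284899.0) | Oc1c(Br)ccc(Br)c1Oc1ccc(Br)cc1Br | target

Total step count: 6. Longest linear sequence: 6 steps (1 to 14).

**Steps most likely to fail**

Step 5.
- What may go wrong: positional scrambling of the diene by proton transfer or 1,5-hydrogen shift before the carbenoid has reacted; carbene transfer to the C2=C3 double bond; self-dimerisation of the diene; decay of the carbenoid faster than its transfer.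
- The fallback sets out from 3 and comes back at 14. Ring A is bought as an arene instead of being built.
- 3 and commercial 3,6-dibromo-2-fluorobenzaldehyde (O=Cc1c(F)c(Br)ccc1Br) are joined by nucleophilic aromatic substitution of the fluoride ortho to the formyl group (K2CO3, DMF, 80 °C). This should give 3,6-dibromo-2-(2,4-dibromophenoxy)benzaldehyde F1.
- Baeyer–Villiger oxidation (mCPBA, CH2Cl2), in which the aryl group carrying the ortho aryloxy donor migrates, should give 3,6-dibromo-2-(2,4-dibromophenoxy)phenyl formate F2.
- Methanolysis (K2CO3 cat., MeOH, 20 °C) then gives 14.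

Step 4.
- What may go wrong: competing removal of the C4 proton, which leads to the linear dienolate; hydrolysis or positional isomerisation of the dienol ether while it is being freed from salts.
- The fallback sets out from 7 and comes back at 14. C6 is inserted into the ketone itself, between the same atoms C1 and C5, so no cyclopentadiene is needed.
- Lewis acid-promoted homologation with trimethylsilyldiazomethane (BF3·OEt2, CH2Cl2, −78 °C, Büchner–Curtius–Schlotterbeck type) has the saturated C5 migrating in preference to the vinylic C2. It should give racemic 3-bromo-2-(2,4-dibromophenoxy)-6-(trimethylsilyl)cyclohex-2-en-1-one F3.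
- Protodesilylation (1 M HCl, THF) gives 3-bromo-2-(2,4-dibromophenoxy)cyclohex-2-en-1-one F4.
- Twofold α′-bromination with PhNMe3Br3 (2 equiv, THF) gives 3,6,6-tribromo-2-(2,4-dibromophenoxy)cyclohex-2-en-1-one F5.
- DBU (CH2Cl2, 0 °C) removes one HBr across C5–C6. The resulting cyclohexa-2,5-dienone is the keto tautomer of 14.

Step 3.
- What may go wrong: dehydrobromination taking another course (loss of the C3 bromide together with a C4 proton); acid-catalysed bromination at C5; further bromination of ring B.
- The fallback sets out from 3 and comes back at 7. The C3 bromide is derived from a carbonyl group, which fixes its position.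
- Regitz diazo transfer to commercial cyclopentane-1,3-dione (O=C1CCC(=O)C1) with 4-acetamidobenzenesulfonyl azide and Et3N in MeCN gives 2-diazocyclopentane-1,3-dione F6.
- Rh2(OAc)4-catalysed O–H insertion of the derived carbenoid into 3 (CH2Cl2, reflux) gives 2-(2,4-dibromophenoxy)-3-hydroxycyclopent-2-en-1-one F7, the enol form of the symmetrical 1,3-dione.
- Ph3PBr2 with Et3N (CH2Cl2, 20 °C) turns this vinylogous acid into the vinylogous acyl bromide 7.

**Further compounds**
F1 | step 5 | 3,6-dibromo-2-(2,4-dibromophenoxy)benzaldehyde | O=Cc1c(Br)ccc(Br)c1Oc1ccc(Br)cc1Br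
F2 | step 5 | 3,6-dibromo-2-(2,4-dibromophenoxy)phenyl formate | O=COc1c(Br)ccc(Br)c1Oc1ccc(Br)cc1Br
F3 | step 4 | racemic 3-bromo-2-(2,4-dibromophenoxy)-6-(trimethylsilyl)cyclohex-2-en-1-one | C[Si](C)(C)C1CCC(Br)=C(Oc2ccc(Br)cc2Br)C1=O
F4 | step 4 | 3-bromo-2-(2,4-dibromophenoxy)cyclohex-2-en-1-one | O=C1CCCC(Br)=C1Oc1ccc(Br)cc1Br
F5 | step 4 | 3,6,6-tribromo-2-(2,4-dibromophenoxy)cyclohex-2-en-1-one | O=C1C(Oc2ccc(Br)cc2Br)=C(Br)CCC1(Br)Br
F6 | step 3 | 2-diazocyclopentane-1,3-dione | [N-]=[N+]=C1C(=O)CCC1=O
F7 | step 3 | 2-(2,4-dibromophenoxy)-3-hydroxycyclopent-2-en-1-one | O=C1CCC(O)=C1Oc1ccc(Br)cc1Br
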